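**Strategy.** Ring B is disconnected last into three pieces: the terminal alkyne of a 2-ethynylchromone (C1', C6'), an α-alkoxyvinyl methoxycarbene of zerovalent chromium (C5', C4', C3') and one CO ligand (C2'). The benzannulation exploits the para relationship of the C2' and C5' oxygens, with the chromone-bearing C1' ortho to C2'. In one operation it forms C5'–C6', C1'–C2' and C2'–C3', closes ring B and delivers the C2' oxygen as the only free phenol, with O4' and O5' already differentiated. The precursor is 5,7-bis(benzyloxy)-2-ethynyl-6-methoxychromone, made from phloroacetophenone; the carbene comes from tert-butyl vinyl ether and Cr(CO)6.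

Key step: step 8

Remarks on the design:
- Ring A carries four oxygen-bearing carbons (C5, C6, C7, C8a). A 1,2,3-trioxygenated benzene such as 2-methoxyresorcinol lacks one of them, so the route starts from 2,4,6-trihydroxyacetophenone and adds the C6 oxygen para to the free phenol. This also fixes the 5,6,7 pattern and excludes the 5,7,8 isomer.
- O5 and O7 are carried as benzyl ethers and not as acetal ethers, because they must survive the acid hydrolysis of an aryl sulfate and an acid cyclodehydration. They leave together with the tert-butyl ether in one Lewis acid step.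
- The target has no stereocentre.

**Route**

Step 1
Reactants: 1 2,4,6-trihydroxyacetophenone
Product: 2 1-[2,4-bis(benzyloxy)-6-hydroxyphenyl]ethan-1-one
Conditions: BnBr (2.05 equiv), K2CO3 (2.2 equiv), DMF, rt
Reagents that add atoms: benzyl bromide, BrCc1ccccc1
Why: Williamson ether synthesis in which the hydroxyl hydrogen-bonded to the acetyl group stays free; the two ortho hydroxyls of 1 are equivalent, so only one regioisomer of the dibenzyl ether can form.

Step 2
Reactants: 2 1-[2,4-bis(benzyloxy)-6-hydroxyphenyl]ethan-1-one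
Product: 4 1-[2,4-bis(benzyloxy)-3,6-dihydroxyphenyl]ethan-1-one, via aryl potassium sulfate 3 (not isolated)
Conditions: K2S2O8 (1.2 equiv), aq. NaOH, pyridine, 15 °C; then aq. HCl, toluene, 80 °C
Reagents that add atoms: K2S2O8 (potassium peroxodisulfate), [K+].[K+].[O-]S(=O)(=O)OOS(=O)(=O)[O-]
Why: Elbs persulfate oxidation, in which the phenoxide attacks the peroxide oxygen through its only para carbon and the aryl sulfate is then hydrolysed by acid, so the new oxygen should land between the two benzyloxy groups.

Step 3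
Reactants: 4 1-[2,4-bis(benzyloxy)-3,6-dihydroxyphenyl]ethan-1-one
Product: 5 1-[2,4-bis(benzyloxy)-6-hydroxy-3-methoxyphenyl]ethan-1-one
Conditions: MeI (1.1 equiv), K2CO3 (1.1 equiv), acetone, 40 °C
Reagents that add atoms: iodomethane, CI
Why: Selective Williamson O-methylation of the non-chelated 3-hydroxyl, while the 6-hydroxyl is held in a hydrogen bond to the ketone and stays free for the later pyranone closure.

Step 4
Reactants: 5 1-[2,4-bis(benzyloxy)-6-hydroxy-3-methoxyphenyl]ethan-1-one; 6 ethyl 3-(trimethylsilyl)propiolate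
Product: 7 1-[2,4-bis(benzyloxy)-6-hydroxy-3-methoxyphenyl]-5-(trimethylsilyl)pent-4-yne-1,3-dione
Conditions: LiN(SiMe3)2 (3.3 equiv), THF, −78 °C; 6 (1.3 equiv), −78 → −10 °C; aq. NH4Cl
Reagents that add atoms: none
Why: Crossed Claisen condensation of the lithium phenoxide-enolate dianion at the ester carbonyl; the silyl group screens the alkyne terminus against conjugate addition and the chelated diketonate is stable to the excess base until the quench.

Step 5
Reactants: 7 1-[2,4-bis(benzyloxy)-6-hydroxy-3-methoxyphenyl]-5-(trimethylsilyl)pent-4-yne-1,3-dione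
Product: 8 5,7-bis(benzyloxy)-6-methoxy-2-[(trimethylsilyl)ethynyl]-4H-chromen-4-one
Conditions: p-TsOH·H2O (cat.), toluene, 4 Å molecular sieves, 80 °C
Reagents that add atoms: none
Why: Acid-catalysed cyclodehydration as in the Baker–Venkataraman chromone synthesis, the free phenol adding to the alkynyl ketone carbonyl with loss of water; benzyl ethers and the C-silyl alkyne tolerate catalytic sulfonic acid.

Step 6
Reactants: 8 5,7-bis(benzyloxy)-6-methoxy-2-[(trimethylsilyl)ethynyl]-4H-chromen-4-one
Product: 9 5,7-bis(benzyloxy)-2-ethynyl-6-methoxy-4H-chromen-4-one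
Conditions: Bu4NF (1.1 equiv), AcOH (1.2 equiv), THF, −20 → 0 °C
Reagents that add atoms: none
Why: Fluoride-induced protodesilylation of an alkynylsilane, buffered with acetic acid so that the medium never becomes basic enough to add nucleophiles to the pyranone or to the electron-poor alkyne.

Step 7
Reactants: 10 tert-butyl vinyl ether; 11 chromium hexacarbonyl
Product: 14 pentacarbonyl[(1-tert-butoxyvinyl)(methoxy)carbene]chromium, via 1-tert-butoxyvinyllithium 12 (not isolated), via lithium acylchromate 13 (not isolated)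
Conditions: 10, t-BuLi, THF/pentane, −78 → 0 °C; Cr(CO)6, Et2O, 0 °C → rt; concentrate; Me3OBF4, CH2Cl2, 0 °C, Ar, dark
Reagents that add atoms: trimethyloxonium tetrafluoroborate (Me3OBF4), C[O+](C)C.F[B-](F)(F)F
Why: Fischer carbene synthesis by α-lithiation of the vinyl ether, addition of the vinyllithium to a CO ligand and O-methylation of the acylchromate with the hard oxonium salt; the tert-butyl group has no α-hydrogen to compete in the lithiation and is an acid-labile phenol protecting group later.

Step 8
Reactants: 9 5,7-bis(benzyloxy)-2-ethynyl-6-methoxy-4H-chromen-4-one; 14 pentacarbonyl[(1-tert-butoxyvinyl)(methoxy)carbene]chromium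
Product: 16 5,7-bis(benzyloxy)-2-(4-tert-butoxy-2-hydroxy-5-methoxyphenyl)-6-methoxy-4H-chromen-4-one, via tricarbonylchromium arene complex 15 (not isolated)
Conditions: 14 (1.5 equiv), THF (0.05 M), 50 °C, Ar; then air, EtOAc, rt
Reagents that add atoms: none
Why: Dötz benzannulation of an alkenyl(alkoxy)carbene complex of zerovalent chromium with a terminal alkyne, a known route to 4-alkoxyphenols: thermal loss of one CO from 14 opens a site for alkyne 9, which inserts into the Cr=C bond so that the carbene carbon bonds to the alkyne CH (C5'–C6') and chromium moves to the chromone-bearing carbon. CO insertion at that carbon (C1'–C2') gives a chromium-bound dienylketene, and ring B is closed by a thermal six-electron disrotatory electrocyclisation between the ketene carbon and the vinyl CH2 (C2'–C3'), a six-membered carbocycle assembled in a formal [3+2+1] sense. Tautomerisation of the cyclohexadienone gives the phenol as its Cr(CO)3 complex 15, which air should decomplex. No stereocentre is formed. The step needs regiocontrol of the alkyne insertion, which the terminal alkyne secures because its hydrogen end, not the chromonyl end, goes next to the carbene carbon; this puts the CO-derived hydroxyl on C2' beside C1', the methoxy carbon C5' para to it and the tert-butoxy carbon at C4'. It also needs CO insertion to outrun cyclisation without CO, which an alkenyl methoxy carbene of chromium in THF favours.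

Step 9
Reactants: 16 5,7-bis(benzyloxy)-2-(4-tert-butoxy-2-hydroxy-5-methoxyphenyl)-6-methoxy-4H-chromen-4-one
Product: 17 5,7-bis(benzyloxy)-2-(4-tert-butoxy-2,5-dimethoxyphenyl)-6-methoxy-4H-chromen-4-one
Conditions: MeI (3 equiv), K2CO3 (2 equiv), DMF, rt
Reagents that add atoms: iodomethane, CI
Why: Williamson O-methylation of the only free phenol in the molecule, so no selectivity question arises.

Step 10
Reactants: 17 5,7-bis(benzyloxy)-2-(4-tert-butoxy-2,5-dimethoxyphenyl)-6-methoxy-4H-chromen-4-one
Product: 18 5,7-dihydroxy-2-(4-hydroxy-2,5-dimethoxyphenyl)-6-methoxy-4H-chromen-4-one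
Conditions: BCl3 (6 equiv), C6HMe5 (6 equiv), CH2Cl2, −78 → −40 °C; MeOH, then water
Reagents that add atoms: none
Why: Lewis acid ether cleavage in which BCl3 ionises the two aryl benzyl ethers and the aryl tert-butyl ether at low temperature, pentamethylbenzene traps the benzyl cations so that C8 and ring B are not C-benzylated, and the three aryl methyl ethers (none peri to the carbonyl) should stay intact.

**Compound list**

1 | 2,4,6-trihydroxyacetophenone | CC(=O)c1c(O)cc(O)cc1O | starting material
2 | 1-[2,4-bis(benzyloxy)-6-hydroxyphenyl]ethan-1-one | CC(=O)c1c(O)cc(OCc2ccccc2)cc1OCc1ccccc1 | intermediate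
3 | potassium 3-acetyl-2,6-bis(benzyloxy)-4-hydroxyphenyl sulfate | CC(=O)c1c(O)cc(OCc2ccccc2)c(OS(=O)(=O)[O-])c1OCc1ccccc1.[K+] | intermediate
4 | 1-[2,4-bis(benzyloxy)-3,6-dihydroxyphenyl]ethan-1-one | CC(=O)c1c(O)cc(OCc2ccccc2)c(O)c1OCc1ccccc1 | intermediate
5 | 1-[2,4-bis(benzyloxy)-6-hydroxy-3-methoxyphenyl]ethan-1-one | CC(=O)c1c(O)cc(OCc2ccccc2)c(OC)c1OCc1ccccc1 | intermediate
6 | ethyl 3-(trimethylsilyl)propiolate | CCOC(=O)C#C[Si](C)(C)C | starting material
7 | 1-[2,4-bis(benzyloxy)-6-hydroxy-3-methoxyphenyl]-5-(trimethylsilyl)pent-4-yne-1,3-dione (largely enolised) | C[Si](C)(C)C#CC(=O)CC(=O)c1c(O)cc(OCc2ccccc2)c(OC)c1OCc1ccccc1 | intermediate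
8 | 5,7-bis(benzyloxy)-6-methoxy-2-[(trimethylsilyl)ethynyl]-4H-chromen-4-one | C[Si](C)(C)C#Cc1cc(=O)c2c(OCc3ccccc3)c(OC)c(OCc3ccccc3)cc2o1 | intermediate
9 | 5,7-bis(benzyloxy)-2-ethynyl-6-methoxy-4H-chromen-4-one | C#Cc1cc(=O)c2c(OCc3ccccc3)c(OC)c(OCc3ccccc3)cc2o1 | intermediate
10 | tert-butyl vinyl ether | C=COC(C)(C)C | starting material
11 | chromium hexacarbonyl, Cr(CO)6 | O=C=[Cr](=C=O)(=C=O)(=C=O)(=C=O)=C=O | starting material
12 | 1-tert-butoxyvinyllithium | [Li]C(=C)OC(C)(C)C | intermediate
13 | lithium pentacarbonyl(2-tert-butoxyacryloyl)chromate | [Li+].[O-]C(=[Cr](=C=O)(=C=O)(=C=O)(=C=O)=C=O)C(=C)OC(C)(C)C | intermediate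
14 | pentacarbonyl[(1-tert-butoxyvinyl)(methoxy)carbene]chromium | COC(=[Cr](=C=O)(=C=O)(=C=O)(=C=O)=C=O)C(=C)OC(C)(C)C | intermediate
15 | tricarbonyl(η6-arene)chromium complex of 16, Cr(CO)3 on the face of ring B (written as arene plus Cr(CO)3 fragment) | CC(C)(C)Oc1cc(O)c(-c2cc(=O)c3c(OCc4ccccc4)c(OC)c(OCc4ccccc4)cc3o2)cc1OC.O=C=[Cr](=C=O)=C=O | intermediate
16 | 5,7-bis(benzyloxy)-2-(4-tert-butoxy-2-hydroxy-5-methoxyphenyl)-6-methoxy-4H-chromen-4-one | CC(C)(C)Oc1cc(O)c(-c2cc(=O)c3c(OCc4ccccc4)c(OC)c(OCc4ccccc4)cc3o2)cc1OC | intermediate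
17 | 5,7-bis(benzyloxy)-2-(4-tert-butoxy-2,5-dimethoxyphenyl)-6-methoxy-4H-chromen-4-one | CC(C)(C)Oc1cc(OC)c(-c2cc(=O)c3c(OCc4ccccc4)c(OC)c(OCc4ccccc4)cc3o2)cc1OC | intermediate
18 | 5,7-dihydroxy-2-(4-hydroxy-2,5-dimethoxyphenyl)-6-methoxy-4H-chromen-4-one | COc1cc(-c2cc(=O)c3c(O)c(OC)c(O)cc3o2)c(OC)cc1O | target

**Count.** Total: 10 steps. Longest linear sequence: 9 steps (steps 1 to 6, then 8, 9 and 10); the carbene branch is the single step 7.

**Steps most likely to fail**

Step 8. The alkyne is conjugated to an electron-poor pyranone, so insertion into the chromium carbene may be slow, cyclisation may occur without CO insertion, or the vinylcarbene complex may decompose before it reacts. The fallback sets out from 5 and comes back at the target 18; it takes ring B with its oxygens already in place and needs neither step 7 nor steps 4 to 6. Purchased 2,5-dimethoxyphenol would be O-benzylated (BnBr, K2CO3, DMF) to 2-(benzyloxy)-1,4-dimethoxybenzene F1. Vilsmeier–Haack formylation (POCl3, DMF) para to the benzyloxy group should give 4-(benzyloxy)-2,5-dimethoxybenzaldehyde F2. Claisen–Schmidt condensation of 5 with F2 (KOH, EtOH, rt) should give (E)-1-[2,4-bis(benzyloxy)-6-hydroxy-3-methoxyphenyl]-3-[4-(benzyloxy)-2,5-dimethoxyphenyl]prop-2-en-1-one F3. Oxidative cyclisation with catalytic I2 in DMSO at 120 °C should give 5,7-bis(benzyloxy)-2-[4-(benzyloxy)-2,5-dimethoxyphenyl]-6-methoxy-4H-chromen-4-one F4. BCl3 and C6HMe5 in CH2Cl2 at −78 °C would then remove the three benzyl groups to give 18.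

Step 4. The enolate may add in conjugate fashion to the ynoate, or the diketonate may attack the alkyne, in place of clean acylation at the ester carbonyl. The fallback sets out from 5 and comes back at 7. It replaces the ester by an aldehyde, which can only be attacked at the carbonyl. The dianion of 5 (LiN(SiMe3)2, THF, −78 °C) would be added to 3-(trimethylsilyl)prop-2-ynal and quenched cold to give racemic 1-[2,4-bis(benzyloxy)-6-hydroxy-3-methoxyphenyl]-3-hydroxy-5-(trimethylsilyl)pent-4-yn-1-one F5. Oxidation of the propargylic alcohol with MnO2 in CH2Cl2 should then give diketone 7.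

Step 2. The phenoxide of 2 is poorly soluble in aqueous alkali, so conversion may be low, and some benzyl ether may be lost during the acid hydrolysis of the sulfate. The fallback sets out from 2 and comes back at 4. It replaces the persulfate substitution by a radical oxidation to the quinone followed by reduction. Teuber oxidation of 2 with (KSO3)2NO (Fremy's salt) in aqueous KH2PO4 and acetone should give 2-acetyl-3,5-bis(benzyloxy)cyclohexa-2,5-diene-1,4-dione F6. Reduction with aqueous Na2S2O4 in EtOAc should then give hydroquinone 4.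

**Further compounds**

F1 | step 8 | 2-(benzyloxy)-1,4-dimethoxybenzene | COc1ccc(OC)c(OCc2ccccc2)c1
F2 | step 8 | 4-(benzyloxy)-2,5-dimethoxybenzaldehyde | COc1cc(OCc2ccccc2)c(OC)cc1C=O
F3 | step 8 | (E)-1-[2,4-bis(benzyloxy)-6-hydroxy-3-methoxyphenyl]-3-[4-(benzyloxy)-2,5-dimethoxyphenyl]prop-2-en-1-one | COc1cc(OCc2ccccc2)c(OC)cc1/C=C/C(=O)c1c(O)cc(OCc2ccccc2)c(OC)c1OCc1ccccc1
F4 | step 8 | 5,7-bis(benzyloxy)-2-[4-(benzyloxy)-2,5-dimethoxyphenyl]-6-methoxy-4H-chromen-4-one | COc1cc(OCc2ccccc2)c(OC)cc1-c1cc(=O)c2c(OCc3ccccc3)c(OC)c(OCc3ccccc3)cc2o1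
F5 | step 4 | 1-[2,4-bis(benzyloxy)-6-hydroxy-3-methoxyphenyl]-3-hydroxy-5-(trimethylsilyl)pent-4-yn-1-one (racemic) | C[Si](C)(C)C#CC(O)CC(=O)c1c(O)cc(OCc2ccccc2)c(OC)c1OCc1ccccc1
F6 | step 2 | 2-acetyl-3,5-bis(benzyloxy)cyclohexa-2,5-diene-1,4-dione | CC(=O)C1=C(OCc2ccccc2)C(=O)C(OCc2ccccc2)=CC1=O
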